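The rate constants are invented; the result is computed.

The target in these flasks is made from substrate and dissolved coupling partner, and none of that partner stands in the liquid at the start; it has to come over from the gas.

common to all: substrate 0.20 M; gas 48 mM (held); time 50 min

| run | temperature |
|---|---|
| east | 50 °C |
| north | 10 °C |
| south-west | 30 °C |

- the best flask by amount of target, in percent of the substrate charged; "all alike" if 1.5 percentage points covers them all (east / north / south-west / all alike)
- amount of target at the end, in percent of the substrate charged, east
- amount of target at the end, in percent of the substrate charged, north
- amount of target at the end, in percent of the substrate charged, south-west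

- at the start none of coupling partner is dissolved
- constants are those at 50 °C; use the activation energies and enthalpies for any other temperature
- in a conversion other conformer counts as not yet reacted

    substrate + coupling partner → target (k1 = 0.80 M⁻¹ min⁻¹, Ea1 = 51.0 kJ mol⁻¹)
    coupling partner + other conformer → isomer of the product (k2 = 0.53 M⁻¹ min⁻¹, Ea2 = 78.0 kJ mol⁻¹)
    substrate ⇌ other conformer (K3 = 0.26, k3 = 7.5 × 10⁻⁴ min⁻¹, Ea3 = 118 kJ mol⁻¹, ΔH3 = −51.0 kJ mol⁻¹)
    gas ⇌ coupling partner, rate k4*(csat - [coupling partner]) (k4 = 0.12 min⁻¹, csat = 48 mM)
    (constants at 50 °C)

We begin by comparing two rates at one moment. Partner arrives at the transfer coefficient 0.12 min⁻¹ times its distance from saturation, 48 mM. It leaves at the constant for making target, 0.80 M⁻¹ min⁻¹ in east, times substrate and partner. Taking up over bringing in, with the charge folded in, gives 1.33 in east, a Damköhler number. Where arrival equals departure, partner rests at saturation divided by one plus that ratio, 20.6 mM in east at the opening. Substrate then falls pseudo-first-order, and over the time this gives 0.823. This number, the substrate's decay constant at the opening rest level of partner multiplied by the time, we call the reach. The fraction made is one minus the exponential of minus the reach, so east gives 56.1%.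

The north flask has the step slower by the factor 15, so its reach is 0.120, or 11.3%. For south-west we roughly take the square root of that factor, which gives 0.372, or 31.1%. East has the longest reach, and it is our choice.

Was one number enough? In east the rest level climbs as substrate falls: with 43.9% of substrate left the same balance gives 30.3 mM, which lengthens the reach. Filling the liquid takes about 8.33 min, which shortens it. In east the opening rate constant towards other conformer, 7.5 × 10⁻⁴ min⁻¹, is far slower than the 0.0165 min⁻¹ towards target, so we leave that path out.

The forecast named east, with 59% for east, 9.7% for north and 30.3% for south-west, holding that “Dissolved gas is mass-transfer limited”. The simulation gives east as the best flask, with 59.1% in east, 9.73% in north and 30.3% in south-west. The east reading is higher than our figure, and the north reading is lower than ours.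

The main reason east stands at 59.1% is that it is read at 50 min and not ten times later: left until 500 min, the same flask holds 96.9% of target, and the wait makes up 92% of what is missing. So the thing to watch in a repeat is the substrate still standing in east, 38% at the reading. For the east flask left until 30 min, the reach becomes 0.494, which gives 39.0%. The simulation gives 37.6%.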